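**Retrosynthetic overview**
- The target is opened at both O1–C2 bonds to an acyclic bis-chalcone, (2E,3E)-1-(2,6-dihydroxy-4-methoxyphenyl)-2,3-bis(4-methoxybenzylidene)-4-(2,4,6-trihydroxyphenyl)butane-1,4-dione. Both pyranone rings are closed last, in one catalytic asymmetric double oxa-Michael/protonation that sets all four stereocentres.
- The bis-chalcone comes from its pentakis-MOM ether (acid-labile protection only).
- The protected diketone comes from two successive aryllithium acylations of one C4 unit: fulgide opening (aryl of the 7-OMe half), carboxylate O-methylation, then ester to ketone (aryl of the 5,7-dihydroxy half).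
- The fulgide comes from (E,E)-bis(4-methoxybenzylidene)succinic acid, made by double Stobbe condensation of diethyl succinate with p-anisaldehyde. The succinate C2–C3 bond becomes C3–C3''.
- The aryllithiums come from ortho-lithiation of the MOM ethers of 5-methoxyresorcinol and phloroglucinol. Ring order: no ring until the last step, then one chromanone, then the other.

Assumption: the target is (2R,3R,2''R,3''R), i.e. 2,3-cis in both rings (flavanone numbering; doubly primed = 7-methoxy half). The route is written for whichever catalyst pseudoenantiomer gives the 2R series.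

**Step 1**
Reactants: 1 diethyl succinate; 2 4-methoxybenzaldehyde (2.2 equiv)
Product: 3 (2E,3E)-2,3-bis(4-methoxybenzylidene)succinic acid
Conditions: NaOEt (3 equiv), EtOH, reflux, 16 h; then 2 M aq NaOH, reflux; HCl to pH 1; recrystallise (amber glass)
Reagents that add atoms: none
Why: Double Stobbe condensation; each aldol/γ-lactonisation/E1cB ring-opening consumes one ester and gives the E-alkene (aryl anti to carboxyl), the classical route to symmetrical bis(arylidene)succinic acids, and the NaOH stage only clears residual half-ester.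

**Step 2**
Reactants: 3 (2E,3E)-2,3-bis(4-methoxybenzylidene)succinic acid
Product: 4 (3E,4E)-3,4-bis(4-methoxybenzylidene)oxolane-2,5-dione (the fulgide)
Conditions: AcCl (neat), reflux, 2 h; evaporate; crystallise (exclude UV light)
Reagents that add atoms: none
Why: Cyclodehydration via the mixed anhydride (standard fulgide formation); the alkene geometry is not touched.

**Step 3**
Reactants: 5 5-methoxyresorcinol
Product: 6 1-methoxy-3,5-bis(methoxymethoxy)benzene
Conditions: NaH (2.3 equiv), DMF, 0 °C; MOMCl (2.3 equiv), 0 °C→rt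
Reagents that add atoms: chloromethyl methyl ether (MOMCl), COCCl
Why: Williamson O-alkylation of both phenoxides (MOM protection); the MOM ethers later act as ortho-lithiation directors and come off under mild acid.

**Step 4**
Reactants: 6 1-methoxy-3,5-bis(methoxymethoxy)benzene; 4 (3E,4E)-3,4-bis(4-methoxybenzylidene)oxolane-2,5-dione
Product: 9 methyl (2E,3E)-4-[4-methoxy-2,6-bis(methoxymethoxy)phenyl]-2,3-bis(4-methoxybenzylidene)-4-oxobutanoate, via aryllithium 7 (not isolated), via lithium keto-carboxylate 8 (not isolated)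
Conditions: 6, n-BuLi (1.05 equiv), THF, 0 °C, 1 h; cannulate into 4 (1.0 equiv), THF, −78 °C; then MeI (5 equiv), DMF, −78 °C→rt
Reagents that add atoms: iodomethane (MeI), CI
Why: Directed ortho-metalation at the site flanked by two MOM ethers (stronger cooperative directors than OMe; any OMe/OMOM regioisomer is removed at this crystalline ester), nucleophilic acyl substitution on the symmetrical anhydride (either C=O gives the same product, and the hindered 2,6-dialkoxyaryl ketone and the carboxylate resist a second addition), then SN2 O-methylation of the carboxylate.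

**Step 5**
Reactants: 10 phloroglucinol
Product: 11 1,3,5-tris(methoxymethoxy)benzene
Conditions: NaH (3.5 equiv), DMF, 0 °C; MOMCl (3.5 equiv), 0 °C→rt
Reagents that add atoms: chloromethyl methyl ether (MOMCl), COCCl
Why: Williamson O-alkylation (MOM protection) of the three phenoxides with the hard electrophile, giving a C3-symmetric arene with a single type of ring C–H.

**Step 6**
Reactants: 11 1,3,5-tris(methoxymethoxy)benzene; 9 methyl (2E,3E)-4-[4-methoxy-2,6-bis(methoxymethoxy)phenyl]-2,3-bis(4-methoxybenzylidene)-4-oxobutanoate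
Product: 13 (2E,3E)-1-[4-methoxy-2,6-bis(methoxymethoxy)phenyl]-2,3-bis(4-methoxybenzylidene)-4-[2,4,6-tris(methoxymethoxy)phenyl]butane-1,4-dione, via aryllithium 12 (not isolated)
Conditions: 11 (1.5 equiv), n-BuLi (1.4 equiv), THF, 0 °C, 1 h; then 9, THF, −78→−20 °C; H2O quench at −20 °C
Reagents that add atoms: none
Why: Directed ortho-metalation (all ring positions equivalent) followed by addition–elimination at the methyl ester; both 2,6-dialkoxyaryl ketones (the one already present and the one formed) are too hindered and electron-rich for 1,2-addition, so the reaction stops at the diketone.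

**Step 7**
Reactants: 13 (2E,3E)-1-[4-methoxy-2,6-bis(methoxymethoxy)phenyl]-2,3-bis(4-methoxybenzylidene)-4-[2,4,6-tris(methoxymethoxy)phenyl]butane-1,4-dione
Product: 14 (2E,3E)-1-(2,6-dihydroxy-4-methoxyphenyl)-2,3-bis(4-methoxybenzylidene)-4-(2,4,6-trihydroxyphenyl)butane-1,4-dione
Conditions: 3 M aq HCl/MeOH/THF (1:4:4), 25 °C, 6–12 h, argon, dark; NaHCO3 to pH 6, extract, precipitate from EtOAc/hexane
Reagents that add atoms: none
Why: Acid-catalysed acetal cleavage (transacetalisation to methylal) removes all five MOM groups; the twisted α-branched chalcones should close only slowly under mild acid at room temperature, so the open bis-chalcone can be isolated.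

**Step 8**
Reactants: 14 (2E,3E)-1-(2,6-dihydroxy-4-methoxyphenyl)-2,3-bis(4-methoxybenzylidene)-4-(2,4,6-trihydroxyphenyl)butane-1,4-dione
Product: 16 (2R,3R)-5,7-dihydroxy-3-[(2R,3R)-5-hydroxy-7-methoxy-2-(4-methoxyphenyl)-4-oxochroman-3-yl]-2-(4-methoxyphenyl)chroman-4-one (CNP0184936.2), via mono-flavanone 15 (not isolated)
Conditions: epi-quinidine- or epi-quinine-derived N-[3,5-bis(trifluoromethyl)phenyl]-N'-(6'-methoxycinchonan-9-yl)squaramide (10 mol %; pseudoenantiomer chosen for the configuration of 16), EtOAc/CH2Cl2 1:3, −30 °C, argon; filter cold through AcOH-washed silica (isomerisation, no co-product)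
Reagents that add atoms: none
Why: Proposed new method: a catalytic enantio- and diastereoselective double 6-endo oxa-Michael/kinetic-protonation cascade on an unactivated α-branched bis-chalcone. Each 2,6-dihydroxyaryl ketone carries its own activator (the 6'-OH···O=C hydrogen bond, kept as the 5-OH chelate, makes closure downhill) and its own nucleophile (2'-OH). The squaramide binds the chelated carbonyl while the quinuclidine deprotonates the 2'-OH and steers it to one face of the (E)-β-carbon, giving C2 = R in both halves under catalyst control, with ee upgraded at the cost of the separable unlike diastereomer. In the resulting 2H-chromen-4-ol the 2-anisyl group sits pseudo-axial to avoid A(1,2) strain with the bulky C3 substituent, so C3 is protonated anti to the aryl, giving the kinetic 2,3-cis ketone (3R), which the weak base does not epimerise at −30 °C. Closest known reaction types: cinchona thiourea/squaramide-catalysed asymmetric oxa-Michael cyclisation of activated 2'-hydroxychalcones (alkylidene β-keto esters) to flavanones, and conjugate addition/enantioselective protonation cascades.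

**Compound list**
1 | diethyl succinate | CCOC(=O)CCC(=O)OCC | starting material
2 | 4-methoxybenzaldehyde | COc1ccc(C=O)cc1 | starting material
3 | (2E,3E)-2,3-bis(4-methoxybenzylidene)succinic acid | OC(=O)/C(=C/c1ccc(OC)cc1)/C(=C\c1ccc(OC)cc1)C(=O)O | intermediate
4 | (3E,4E)-3,4-bis(4-methoxybenzylidene)oxolane-2,5-dione | O=C1OC(=O)/C(=C/c2ccc(OC)cc2)/C1=C\c2ccc(OC)cc2 | intermediate
5 | 5-methoxyresorcinol | COc1cc(O)cc(O)c1 | starting material
6 | 1-methoxy-3,5-bis(methoxymethoxy)benzene | COCOc1cc(OC)cc(OCOC)c1 | intermediate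
7 | [4-methoxy-2,6-bis(methoxymethoxy)phenyl]lithium | [Li]c1c(OCOC)cc(OC)cc1OCOC | intermediate
8 | lithium (2E,3E)-4-[4-methoxy-2,6-bis(methoxymethoxy)phenyl]-2,3-bis(4-methoxybenzylidene)-4-oxobutanoate | [Li+].[O-]C(=O)/C(=C/c1ccc(OC)cc1)/C(=C\c1ccc(OC)cc1)C(=O)c1c(OCOC)cc(OC)cc1OCOC | intermediate
9 | methyl (2E,3E)-4-[4-methoxy-2,6-bis(methoxymethoxy)phenyl]-2,3-bis(4-methoxybenzylidene)-4-oxobutanoate | COC(=O)/C(=C/c1ccc(OC)cc1)/C(=C\c1ccc(OC)cc1)C(=O)c1c(OCOC)cc(OC)cc1OCOC | intermediate
10 | phloroglucinol | Oc1cc(O)cc(O)c1 | starting material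
11 | 1,3,5-tris(methoxymethoxy)benzene | COCOc1cc(OCOC)cc(OCOC)c1 | intermediate
12 | [2,4,6-tris(methoxymethoxy)phenyl]lithium | [Li]c1c(OCOC)cc(OCOC)cc1OCOC | intermediate
13 | (2E,3E)-1-[4-methoxy-2,6-bis(methoxymethoxy)phenyl]-2,3-bis(4-methoxybenzylidene)-4-[2,4,6-tris(methoxymethoxy)phenyl]butane-1,4-dione | COCOc1cc(OCOC)c(C(=O)/C(=C/c2ccc(OC)cc2)/C(=C\c2ccc(OC)cc2)C(=O)c2c(OCOC)cc(OC)cc2OCOC)c(OCOC)c1 | intermediate
14 | (2E,3E)-1-(2,6-dihydroxy-4-methoxyphenyl)-2,3-bis(4-methoxybenzylidene)-4-(2,4,6-trihydroxyphenyl)butane-1,4-dione | Oc1cc(O)c(C(=O)/C(=C/c2ccc(OC)cc2)/C(=C\c2ccc(OC)cc2)C(=O)c2c(O)cc(OC)cc2O)c(O)c1 | intermediate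
15 | (2E)-2-[(2R,3R)-5,7-dihydroxy-2-(4-methoxyphenyl)-4-oxochroman-3-yl]-1-(2,6-dihydroxy-4-methoxyphenyl)-3-(4-methoxyphenyl)prop-2-en-1-one (shown with the trihydroxyphenyl half closed first; either half may close first) | COc1ccc([C@@H]2Oc3cc(O)cc(O)c3C(=O)[C@@H]2/C(=C\c2ccc(OC)cc2)C(=O)c2c(O)cc(OC)cc2O)cc1 | intermediate
16 | (2R,3R)-5,7-dihydroxy-3-[(2R,3R)-5-hydroxy-7-methoxy-2-(4-methoxyphenyl)-4-oxochroman-3-yl]-2-(4-methoxyphenyl)chroman-4-one (2,3-cis and 2'',3''-cis) | COc1ccc([C@@H]2Oc3cc(O)cc(O)c3C(=O)[C@@H]2[C@H]2C(=O)c3c(O)cc(OC)cc3O[C@H]2c2ccc(OC)cc2)cc1 | target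

**Step count and risks**
Total step count: 8. Longest linear sequence: 6 (steps 1, 2, 4, 6, 7, 8); steps 3 and 5 are one-step side branches.

Three steps most likely to fail:

1. Step 8 (the proposed new step). Risks: low ee or dr, cis→trans epimerisation at C3/C3'', or γ-protonation of the intermediate dienol. Fallback with known chemistry, setting out from 14 and returning at 16: close both rings with an achiral amine base (cat. Et3N, THF, −20 °C, AcOH quench), the ordinary base-mediated chalcone→flavanone isomerisation under the same kinetic-protonation regime. Separate the like cis,cis pair from the other diastereomers by reversed-phase chromatography; this pair is 16 together with the enantiomer of the target F1. Resolve it by preparative chiral HPLC on an amylose carbamate phase to obtain 16.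

2. Step 6. Risks: sluggish addition of the di-ortho-substituted aryllithium to the hindered ester, or conjugate addition to the existing enone. Fallback setting out from 4 and returning at 13: run step 4 with an aqueous HCl quench in place of MeI to isolate the keto acid F2. Convert it with EtSH/EDC/DMAP into the S-ethyl thioester F3. Couple F3 under Pd catalysis (PdCl2(PPh3)2, THF/toluene, rt; Fukuyama ketone synthesis) with the arylzinc chloride F4, made from 12 and ZnCl2; the soft organozinc does not touch ketones or enones. This gives 13.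

3. Step 7. Risks: acid-promoted, non-selective ring closure before the bis-chalcone is isolated, or incomplete removal of five MOM groups. Fallback setting out from 13 and returning at 14: push the deprotection to completion under forcing acid (6 M HCl/MeOH, 60 °C), accepting full cyclisation to the stereorandom biflavanone F5. Then reopen both pyranone rings by the classical alkaline flavanone→chalcone retro-oxa-Michael (10% aq KOH/EtOH, 0 °C, argon), acidify cold to pH 5 with AcOH and extract at once to recover 14.

**Further compounds**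
F1 | step 8 | (2S,3S)-5,7-dihydroxy-3-[(2S,3S)-5-hydroxy-7-methoxy-2-(4-methoxyphenyl)-4-oxochroman-3-yl]-2-(4-methoxyphenyl)chroman-4-one (enantiomer of 16) | COc1ccc([C@H]2Oc3cc(O)cc(O)c3C(=O)[C@H]2[C@@H]2C(=O)c3c(O)cc(OC)cc3O[C@@H]2c2ccc(OC)cc2)cc1
F2 | step 6 | (2E,3E)-4-[4-methoxy-2,6-bis(methoxymethoxy)phenyl]-2,3-bis(4-methoxybenzylidene)-4-oxobutanoic acid | OC(=O)/C(=C/c1ccc(OC)cc1)/C(=C\c1ccc(OC)cc1)C(=O)c1c(OCOC)cc(OC)cc1OCOC
F3 | step 6 | S-ethyl (2E,3E)-4-[4-methoxy-2,6-bis(methoxymethoxy)phenyl]-2,3-bis(4-methoxybenzylidene)-4-oxobutanethioate | CCSC(=O)/C(=C/c1ccc(OC)cc1)/C(=C\c1ccc(OC)cc1)C(=O)c1c(OCOC)cc(OC)cc1OCOC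
F4 | step 6 | chloro[2,4,6-tris(methoxymethoxy)phenyl]zinc | Cl[Zn]c1c(OCOC)cc(OCOC)cc1OCOC
F5 | step 7 | 5,7-dihydroxy-3-[5-hydroxy-7-methoxy-2-(4-methoxyphenyl)-4-oxochroman-3-yl]-2-(4-methoxyphenyl)chroman-4-one (mixture of stereoisomers at C2, C3, C2'', C3'') | COc1ccc(C2Oc3cc(O)cc(O)c3C(=O)C2C2C(=O)c3c(O)cc(OC)cc3OC2c2ccc(OC)cc2)cc1
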